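## Analysis of the target

Target 26 is (1R,6S,7S,8S)-5-methoxy-8-(4-methoxy-2-oxo-2H-pyran-6-yl)-7-phenyl-1-(2-phenylethyl)-2-oxabicyclo[4.2.0]oct-4-en-3-one. It is a cyclobutane fused along one bond to a 4-methoxy-5,6-dihydro-2-pyranone, with a 4-methoxy-2-pyranone as a substituent. The cyclobutane carbons are called Ca (C1, quaternary, bearing the lactone oxygen and the phenethyl chain), Cb (C6, ring-fusion CH bearing the enol-ether carbon of the lactone), Cc (C7, CHPh) and Cd (C8, CH bearing C6 of the pyranone). All four stereocentres lie on this ring. The oxygen at Ca, the acyl carbon at Cb and the phenyl group at Cc are on one face (the α face below); the phenethyl chain at Ca and the pyranone at Cd are on the other (β face). Both Cb and Cd carry carbonyl-level carbons β to the Ca oxygen, so a free Ca hydroxyl next to an aldehyde or ketone on Cb or Cd is a 2-acylcyclobutanol that opens by retro-aldol cleavage. Once Ca–O is acylated, a base that removes Cb–H or Cd–H can expel the carboxylate or epimerise. The synthesis is hard because four contiguous, differently substituted centres must be set on a strained ring, in a head-to-tail pattern that a crossed photodimerisation of two pyranones could not deliver selectively, and in one absolute sense. The strategy rests on one feature: Ca is at the carbonyl level with Cd as its α-carbon, while Cb (one-carbon oxygenated arm) and Cc (phenyl) are cis. Ca–Cd can therefore come from a ketene equivalent and Cb–Cc from a (Z)-styrene whose aryl ring and allylic CH2O arm are tied through oxygen, that is C3=C4 of 2H-chromene 2.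

## Retrosynthetic reasoning

**26 to 25.** The two O–CH3 bonds are cut last. Both are enol ethers of 1,3-dicarbonyl units of similar acidity, so one O-alkylation can close the synthesis and the acid-sensitive vinylogous esters are absent from every earlier step.

**25 to 23 (through 24).** The pyranone is opened at its O1–C2 bond. Closing that bond forward through acylketene 24 needs only heat, which matters because Cd–H in 23 is α to a ketone and β to the lactone oxygen and would not tolerate base.

**23 to 22, and 22 to 18 plus 21.** The bond between the carbonyl carbon on Cd and its α-carbon is cut, after adjusting the oxidation level. This leaves a plain aldehyde on Cd and brings the remaining four pyranone carbons in one masked reagent, 21 (made from 19). The forward reaction must be a Lewis-acid aldol, again to avoid an enolate at Cd.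

**18 to 17 to 16.** The Cd arm is returned to the alcohol and then to the benzyl ether that has carried it since the ring was built. The benzyl ether is chosen because it survives every step from amide activation to the lactone closure.

**16 to 15.** The lactone is cut at C4–C5, not at the ester C–O bond. Closing the ester bond last would need a free Ca hydroxyl beside a carbonyl on Cb, which is the retro-aldol situation. So the ester is made first and the ring is closed by a reductive intramolecular enolate addition onto the Cb aldehyde.

**15 to 11 (through 14, 13, 12).** The ester at Ca and the aldehyde at Cb are traced to a diol. The primary hydroxyl is masked, the tertiary one acylated, and only then is the primary carbon oxidised, so Ca–O is acylated before any carbonyl exists on the ring.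

**11 to 10.** The primary oxygen of 11 is reconnected to the ortho carbon of the Cc phenyl ring. This turns the cis pair Cb–CH2O / Cc–aryl into a pyran ring. The gain is that the cis relation becomes a ring fusion, Cb cannot epimerise next to a ketone, and the two faces of that ketone become different. Forward, the C(aryl)–O bond must be hydrogenolysed without touching the benzyl ether.

**10 to 9.** The Ca–CH2 bond of the phenethyl chain is cut to a cyclobutanone and a weakly basic phenethyl organometallic. The nucleophile has to enter on the convex face and must not enolise the ketone.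

**9 to 6 plus 2 (through 7 and 8).** Ca–Cb and Cc–Cd are cut together. This pairing puts Ca and Cd in a ketene-type partner and Cb, Cc in an electron-rich cyclic styrene. The other pairing (Ca–Cd and Cb–Cc) would need an enol-type alkene and a cinnamyl partner with no polar bias. The forward reaction has to set three stereocentres and the absolute configuration.

**6 to 3 plus 4, and 2 to 1.** The amide C–N bond is cut to a commercial acid and a commercial C2-symmetric amine. The chromene is traced to an aryl propargyl ether by a thermal rearrangement. Both are short, so the risk sits in the cycloaddition.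

## Alternatives that were turned down

**Alternative 1:** Both heterocycles are disconnected at their O–C2 bonds at once, back to the cyclobutanol A1, which carries a dioxinone on Cb and a dioxinonyl-acetyl group on Cd. Forward, heating A1 would release two molecules of acetone; the acylketene on Cb would be trapped by the Ca hydroxyl and the one on the Cd side chain by its own enol, giving A2, which is the same compound as 25. In its favour, the step is neutral and forms both rings in one operation. On endgame step count it is stronger than the chosen route, which spends steps 10 and 14 to 16 on the same result. Against it, the plan says nothing about the cyclobutane or its four stereocentres. A1 also has a free Ca hydroxyl beside a ketone on Cd, the 2-acylcyclobutanol that retro-aldol cleavage opens at thermolysis temperature. The hindered tertiary hydroxyl is a slow trap for an acylketene, so intermolecular capture competes. The chosen strategy gives up the one-pot double closure but acylates Ca–O before any carbonyl is raised on the ring, and it supplies the ring itself.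

**Alternative 2:** The Ca–Cb bond is disconnected, leading to the flat pyranone ester A3. Forward, UV irradiation would close A3 by 4π-electrocyclisation to the bicyclic β-lactone A4. In its favour, A3 comes from condensation chemistry, and one photochemical step creates the four-membered ring, the quaternary Ca and the cis Ca–O/Cb–acyl relation. In steps to a cyclobutane it is shorter than steps 1 to 4 here. Against it, A3 is achiral and offers no handle for absolute control, so A4 would be racemic. A4 is a strained β-lactone that reverts or fragments on warming. Cc and Cd are still sp2 in A4, and syn delivery of hydrogen to the tetrasubstituted cyclobutene would place phenyl and ester cis, whereas the target has them trans. Cd would then have to be inverted next to a β-acyloxy leaving group. The β-lactone carbonyl would still need a two-carbon homologation. The chosen strategy sets Cb, Cc and Cd in their final relation in the ring-forming step and controls the absolute sense with an auxiliary.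

**Alternative 3:** The Cb–Cc bond is disconnected, leading to the cyclopentane A5 with a mesylate on Cb flanked by two tertiary carbinols. Forward, alkoxide formation would drive a 1,2-shift of Cc onto Cb with loss of mesylate, and the Ca alkoxide would lactonise onto the ester to give A6. In its favour, the shift is stereospecific (retention at Cc, inversion at Cb), stereocontrol on a five-membered ring is more routine, and A6 already holds the β-keto lactone. On the lactone it is more direct than steps 5 to 10 here. Against it, contraction from a five- to a four-membered ring costs roughly 20 kcal/mol of strain, paid only by carbonyl formation. The Ca alkoxide also flanks the mesylate, so a shift from that side competes. The first-formed product is a Ca alkoxide beside a Cb ketone, whose retro-aldol reopening competes with lactonisation. A5 has five contiguous stereocentres and would be long to make. The chosen strategy pays the strain with the energy of a keteniminium ion and never exposes a cyclobutanolate next to a ketone.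

Key step: step 3

Remark on the chemistry: the facial sense of the (2S,5S)-auxiliary is taken from the steric model given in step 3; should it prove opposite, the (2R,5R)-amide would be used and nothing else would change.

## Route

Step 1
Reactants: 1 phenyl propargyl ether
Product: 2 2H-chromene
Conditions: PhNEt2, 215 °C
Reagents that add atoms: none
Why: Thermal aryl propargyl ether rearrangement: Claisen [3,3]-shift to the ortho-allenyl dienone, hydrogen shift to the ortho-quinone methide and 6π-electrocyclisation should give the chromene; no stereocentre is formed.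

Step 2
Reactants: 3 3-(benzyloxy)propanoic acid; 4 (2S,5S)-2,5-dimethylpyrrolidine
Product: 6 3-(benzyloxy)-1-[(2S,5S)-2,5-dimethylpyrrolidin-1-yl]propan-1-one, via 3-(benzyloxy)propanoyl chloride 5 (not isolated)
Conditions: (COCl)2, cat. DMF, CH2Cl2, 0 → 20 °C; then 4, Et3N, CH2Cl2, 0 °C
Reagents that add atoms: none
Why: Acid chloride formation followed by N-acylation, the reliable way to acylate a hindered secondary amine; the two stereocentres of the amine are not touched.

Step 3
Reactants: 6 3-(benzyloxy)-1-[(2S,5S)-2,5-dimethylpyrrolidin-1-yl]propan-1-one; 2 2H-chromene (3 equiv)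
Product: 9 (1S,2aS,8bR)-1-[(benzyloxy)methyl]-1,2a,3,8b-tetrahydro-2H-cyclobuta[c]chromen-2-one, via keteniminium triflate 7 (not isolated), via cyclobutaniminium triflate 8 (not isolated)
Conditions: Tf2O (1.1 equiv), 2,6-di-tert-butylpyridine (1.2 equiv), ClCH2CH2Cl, −20 → 60 °C; then H2O, CH2Cl2, 20 °C
Reagents that add atoms: water, O
Why: Triflic anhydride O-sulfonylates amide 6 and the hindered pyridine removes an α-proton, so that loss of triflate gives keteniminium 7, a strongly electrophilic ketene surrogate that does not dimerise. The closest known reaction type is the keteniminium–alkene [2+2] cycloaddition of amides of C2-symmetric 2,5-dimethylpyrrolidine, which gives cyclobutanones after hydrolysis. The addition is asynchronous: C3 of 2 attacks the central carbon of 7 (Ca–Cb bond) to give a benzylic cation at C4 stabilised by the ortho ether oxygen, and the enamine carbon then closes on C4 (Cc–Cd bond), so the four-membered ring is closed by a formal 4-exo-trig collapse of the cation–enamine pair. Regiochemistry therefore follows from the polarisation of the ortho-alkoxystyrene. The cis relation of Cb and Cc cannot be lost, because both carbons are held in the pyran ring and the cation cannot rotate. The benzyloxymethyl group at Cd should settle on the convex face, trans to the aryl group at Cc, because iminium 8 can equilibrate through its enamine before hydrolysis. The absolute configuration is set by the auxiliary: its C2 axis leaves a single keteniminium geometry, and the methyl group that flanks the line of approach forces the allylic CH2 of 2 to the other side, so one enantiotopic face of the alkene is preferred. The step needs cycloaddition to outrun hydride loss from C2 of 2 and loss of the β-aryloxy group, which the non-nucleophilic base, cold activation and neutral hydrolysis are meant to secure.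

Step 4
Reactants: 9 (1S,2aS,8bR)-1-[(benzyloxy)methyl]-1,2a,3,8b-tetrahydro-2H-cyclobuta[c]chromen-2-one
Product: 10 (1S,2S,2aS,8bR)-1-[(benzyloxy)methyl]-2-(2-phenylethyl)-1,2a,3,8b-tetrahydro-2H-cyclobuta[c]chromen-2-ol (hydroxyl cis to the pyran ring)
Conditions: PhCH2CH2MgCl, CeCl3, THF, −78 °C; then H2O
Reagents that add atoms: 2-phenylethylmagnesium chloride, Cl[Mg]CCc1ccccc1
Why: Organocerium 1,2-addition: the weakly basic reagent should add faster than it enolises, which matters because an enolate toward Cb would expel the aryloxide. Attack is expected on the convex face, anti to the cross-ring aryl group at Cc and to the pyran ring, which places the hydroxyl at Ca on the α face.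

Step 5
Reactants: 10 (1S,2S,2aS,8bR)-1-[(benzyloxy)methyl]-2-(2-phenylethyl)-1,2a,3,8b-tetrahydro-2H-cyclobuta[c]chromen-2-ol
Product: 11 4-[(benzyloxy)methyl]-2-(hydroxymethyl)-3-phenyl-1-(2-phenylethyl)cyclobutan-1-ol (OH, CH2OH and phenyl on the α face; phenethyl and CH2OBn on the β face)
Conditions: Ni(cod)2 (20 mol %), 1,3-bis(2,6-diisopropylphenyl)imidazolinium chloride (40 mol %), NaOt-Bu (2.5 equiv), H2 (1 bar), m-xylene, 120 °C; then H2O
Reagents that add atoms: none
Why: Nickel–carbene-catalysed hydrogenolysis of the C(aryl)–O bond of an alkyl aryl ether: zerovalent nickel inserts into the aryl–oxygen bond, dihydrogen cleaves the aryl–nickel alkoxide, and arene plus alkoxide are released. The electron-rich carbene ligand is used because a plain ortho-alkyl phenyl ether is too unreactive for phosphine–hydrosilane systems; benzyl alkyl ethers react more slowly than aryl ethers under these conditions and no stereocentre is involved.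

Step 6
Reactants: 11 4-[(benzyloxy)methyl]-2-(hydroxymethyl)-3-phenyl-1-(2-phenylethyl)cyclobutan-1-ol
Product: 12 4-[(benzyloxy)methyl]-3-phenyl-1-(2-phenylethyl)-2-{[(triethylsilyl)oxy]methyl}cyclobutan-1-ol
Conditions: Et3SiCl (1.05 equiv), imidazole, CH2Cl2, −20 → 0 °C
Reagents that add atoms: chlorotriethylsilane, CC[Si](Cl)(CC)CC
Why: Silylation is far faster at the primary hydroxyl than at the flanked tertiary cyclobutanol, so the two oxygens are told apart.

Step 7
Reactants: 12 4-[(benzyloxy)methyl]-3-phenyl-1-(2-phenylethyl)-2-{[(triethylsilyl)oxy]methyl}cyclobutan-1-ol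
Product: 13 4-[(benzyloxy)methyl]-3-phenyl-1-(2-phenylethyl)-2-{[(triethylsilyl)oxy]methyl}cyclobutyl bromoacetate
Conditions: BrCH2COBr, pyridine, cat. DMAP, CH2Cl2, 0 → 20 °C
Reagents that add atoms: bromoacetyl bromide, BrCC(Br)=O
Why: O-Acylation of the tertiary alcohol with a reactive acid bromide. Doing it now, before any carbonyl exists on Cb or Cd, removes the retro-aldol pathway and installs the two lactone carbons.

Step 8
Reactants: 13 4-[(benzyloxy)methyl]-3-phenyl-1-(2-phenylethyl)-2-{[(triethylsilyl)oxy]methyl}cyclobutyl bromoacetate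
Product: 14 4-[(benzyloxy)methyl]-2-(hydroxymethyl)-3-phenyl-1-(2-phenylethyl)cyclobutyl bromoacetate
Conditions: AcOH–THF–H2O (3:1:1), 20 °C
Reagents that add atoms: none
Why: Mild acid solvolysis of a primary triethylsilyl ether; the bromoacetate and the benzyl ether are stable, and the non-basic medium disfavours acyl migration to the freed hydroxyl.

Step 9
Reactants: 14 4-[(benzyloxy)methyl]-2-(hydroxymethyl)-3-phenyl-1-(2-phenylethyl)cyclobutyl bromoacetate
Product: 15 4-[(benzyloxy)methyl]-2-formyl-3-phenyl-1-(2-phenylethyl)cyclobutyl bromoacetate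
Conditions: Dess–Martin periodinane, CH2Cl2, 0 → 20 °C
Reagents that add atoms: none
Why: Dess–Martin oxidation is non-basic, so the aldehyde should form without epimerisation at Cb or loss of the β-acyloxy group; 15 would be used without chromatography.

Step 10
Reactants: 15 4-[(benzyloxy)methyl]-2-formyl-3-phenyl-1-(2-phenylethyl)cyclobutyl bromoacetate
Product: 16 8-[(benzyloxy)methyl]-5-hydroxy-7-phenyl-1-(2-phenylethyl)-2-oxabicyclo[4.2.0]octan-3-one (cyclobutane configuration as in 26; either or both C5 epimers)
Conditions: SmI2 (2.2 equiv), THF, −78 °C; then aq. NH4Cl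
Reagents that add atoms: none
Why: Intramolecular Reformatsky reaction of a β-(bromoacetoxy) aldehyde: divalent samarium reduces the C–Br bond to a trivalent samarium enolate, which adds to the aldehyde through a six-membered chelate and closes the δ-lactone. The new carbinol centre is oxidised later, so its configuration does not matter.

Step 11
Reactants: 16 8-[(benzyloxy)methyl]-5-hydroxy-7-phenyl-1-(2-phenylethyl)-2-oxabicyclo[4.2.0]octan-3-one
Product: 17 5-hydroxy-8-(hydroxymethyl)-7-phenyl-1-(2-phenylethyl)-2-oxabicyclo[4.2.0]octan-3-one
Conditions: H2 (1 bar), 10% Pd/C, EtOAc, 20 °C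
Reagents that add atoms: none
Why: Hydrogenolysis of the benzyl ether; the lactone, the secondary alcohol and the arylcyclobutane carry no group that is reduced under these conditions.

Step 12
Reactants: 17 5-hydroxy-8-(hydroxymethyl)-7-phenyl-1-(2-phenylethyl)-2-oxabicyclo[4.2.0]octan-3-one
Product: 18 5-hydroxy-3-oxo-7-phenyl-1-(2-phenylethyl)-2-oxabicyclo[4.2.0]octane-8-carbaldehyde
Conditions: TEMPO (10 mol %), PhI(OAc)2 (1.1 equiv), CH2Cl2, 20 °C
Reagents that add atoms: none
Why: Oxoammonium oxidation is selective for the primary over the secondary alcohol and runs without base, so Cd keeps its configuration and the β-acyloxy group stays.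

Step 13
Reactants: 19 2,2,6-trimethyl-4H-1,3-dioxin-4-one
Product: 21 trimethyl[(2,2-dimethyl-6-methylidene-6H-1,3-dioxin-4-yl)oxy]silane, via lithium dienolate 20 (not isolated)
Conditions: LiN(i-Pr)2, THF, −78 °C; then Me3SiCl, −78 → 20 °C
Reagents that add atoms: chlorotrimethylsilane, C[Si](C)(C)Cl
Why: γ-Deprotonation of the vinylogous ester and O-silylation of the dienolate give the silyl dienol ether used as a masked acetoacetate.

Step 14
Reactants: 18 5-hydroxy-3-oxo-7-phenyl-1-(2-phenylethyl)-2-oxabicyclo[4.2.0]octane-8-carbaldehyde; 21 trimethyl[(2,2-dimethyl-6-methylidene-6H-1,3-dioxin-4-yl)oxy]silane (3 equiv)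
Product: 22 8-[2-(2,2-dimethyl-4-oxo-4H-1,3-dioxin-6-yl)-1-hydroxyethyl]-5-hydroxy-7-phenyl-1-(2-phenylethyl)-2-oxabicyclo[4.2.0]octan-3-one (carbinol epimers)
Conditions: BF3·OEt2, CH2Cl2, −78 °C; aq. NaHCO3 work-up
Reagents that add atoms: none
Why: Vinylogous Mukaiyama aldol addition at the γ-carbon of the dienol ether under Lewis acid, so no enolate is formed at Cd; the excess of 21 allows for silyl transfer to the free hydroxyl, and the new carbinol is oxidised in the next step.

Step 15
Reactants: 22 8-[2-(2,2-dimethyl-4-oxo-4H-1,3-dioxin-6-yl)-1-hydroxyethyl]-5-hydroxy-7-phenyl-1-(2-phenylethyl)-2-oxabicyclo[4.2.0]octan-3-one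
Product: 23 8-[(2,2-dimethyl-4-oxo-4H-1,3-dioxin-6-yl)acetyl]-5-hydroxy-7-phenyl-1-(2-phenylethyl)-2-oxabicyclo[4.2.0]oct-4-en-3-one (β-keto lactone written as its enol)
Conditions: Dess–Martin periodinane (3 equiv), CH2Cl2, 20 °C
Reagents that add atoms: none
Why: Dess–Martin oxidation of both secondary alcohols at once converges the carbinol epimers into one compound with both 1,3-dicarbonyl units; the medium is non-basic.

Step 16
Reactants: 23 8-[(2,2-dimethyl-4-oxo-4H-1,3-dioxin-6-yl)acetyl]-5-hydroxy-7-phenyl-1-(2-phenylethyl)-2-oxabicyclo[4.2.0]oct-4-en-3-one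
Product: 25 (1R,6S,7S,8S)-5-hydroxy-8-(4-hydroxy-2-oxo-2H-pyran-6-yl)-7-phenyl-1-(2-phenylethyl)-2-oxabicyclo[4.2.0]oct-4-en-3-one, via acylketene 24 (not isolated)
Conditions: PhMe (dilute), 110 °C
Reagents that add atoms: none
Why: Thermal retro-[4+2] loss of acetone from the dioxinone gives acylketene 24, whose ketone enol oxygen adds to the ketene carbon to close the 4-hydroxy-2-pyranone; the conditions are neutral, so the Cd centre is not at risk.

Step 17
Reactants: 25 (1R,6S,7S,8S)-5-hydroxy-8-(4-hydroxy-2-oxo-2H-pyran-6-yl)-7-phenyl-1-(2-phenylethyl)-2-oxabicyclo[4.2.0]oct-4-en-3-one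
Product: 26 (1R,6S,7S,8S)-5-methoxy-8-(4-methoxy-2-oxo-2H-pyran-6-yl)-7-phenyl-1-(2-phenylethyl)-2-oxabicyclo[4.2.0]oct-4-en-3-one
Conditions: Me2SO4 (2.5 equiv), K2CO3, acetone, 56 °C
Reagents that add atoms: dimethyl sulfate, COS(=O)(=O)OC
Why: O-Methylation of the two vinylogous acids with a hard electrophile is the standard way to 4-methoxy-2-pyranones and 4-methoxy-5,6-dihydro-2-pyranones; carbonate is too weak to remove Cb–H or Cd–H.

## Compound list

1 | phenyl propargyl ether | C#CCOc1ccccc1 | starting material
2 | 2H-chromene | C1=Cc2ccccc2OC1 | intermediate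
3 | 3-(benzyloxy)propanoic acid | OC(=O)CCOCc1ccccc1 | starting material
4 | (2S,5S)-2,5-dimethylpyrrolidine | C[C@H]1CC[C@H](C)N1 | starting material
5 | 3-(benzyloxy)propanoyl chloride | ClC(=O)CCOCc1ccccc1 | intermediate (not isolated)
6 | 3-(benzyloxy)-1-[(2S,5S)-2,5-dimethylpyrrolidin-1-yl]propan-1-one | O=C(CCOCc1ccccc1)N1[C@@H](C)CC[C@@H]1C | intermediate
7 | keteniminium triflate from 6 | C[C@H]1CC[C@H](C)[N+]1=C=CCOCc1ccccc1.[O-]S(=O)(=O)C(F)(F)F | intermediate (not isolated)
8 | cyclobutaniminium triflate (iminium of 9 with the auxiliary) | C[C@H]1CC[C@H](C)[N+]1=C1[C@@H]2COc3ccccc3[C@@H]2[C@H]1COCc1ccccc1.[O-]S(=O)(=O)C(F)(F)F | intermediate (not isolated)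
9 | (1S,2aS,8bR)-1-[(benzyloxy)methyl]-1,2a,3,8b-tetrahydro-2H-cyclobuta[c]chromen-2-one | O=C1[C@@H]2COc3ccccc3[C@@H]2[C@H]1COCc1ccccc1 | intermediate
10 | (1S,2S,2aS,8bR)-1-[(benzyloxy)methyl]-2-(2-phenylethyl)-1,2a,3,8b-tetrahydro-2H-cyclobuta[c]chromen-2-ol | O[C@]2(CCc3ccccc3)[C@@H]4COc5ccccc5[C@@H]4[C@H]2COCc1ccccc1 | intermediate
11 | 4-[(benzyloxy)methyl]-2-(hydroxymethyl)-3-phenyl-1-(2-phenylethyl)cyclobutan-1-ol (OH, CH2OH, Ph on the α face) | O[C@]2(CCc3ccccc3)[C@H](CO)[C@H](c1ccccc1)[C@H]2COCc1ccccc1 | intermediate
12 | primary triethylsilyl ether of 11 | O[C@]2(CCc3ccccc3)[C@H](CO[Si](CC)(CC)CC)[C@H](c1ccccc1)[C@H]2COCc1ccccc1 | intermediate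
13 | bromoacetate of 12 at the tertiary oxygen | BrCC(=O)O[C@]2(CCc3ccccc3)[C@H](CO[Si](CC)(CC)CC)[C@H](c1ccccc1)[C@H]2COCc1ccccc1 | intermediate
14 | 4-[(benzyloxy)methyl]-2-(hydroxymethyl)-3-phenyl-1-(2-phenylethyl)cyclobutyl bromoacetate | BrCC(=O)O[C@]2(CCc3ccccc3)[C@H](CO)[C@H](c1ccccc1)[C@H]2COCc1ccccc1 | intermediate
15 | 4-[(benzyloxy)methyl]-2-formyl-3-phenyl-1-(2-phenylethyl)cyclobutyl bromoacetate | BrCC(=O)O[C@]2(CCc3ccccc3)[C@H](C=O)[C@H](c1ccccc1)[C@H]2COCc1ccccc1 | intermediate
16 | 8-[(benzyloxy)methyl]-5-hydroxy-7-phenyl-1-(2-phenylethyl)-2-oxabicyclo[4.2.0]octan-3-one (C5 epimers) | OC1CC(=O)O[C@]2(CCc3ccccc3)[C@H]1[C@H](c1ccccc1)[C@H]2COCc1ccccc1 | intermediate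
17 | 5-hydroxy-8-(hydroxymethyl)-7-phenyl-1-(2-phenylethyl)-2-oxabicyclo[4.2.0]octan-3-one | OC1CC(=O)O[C@]2(CCc3ccccc3)[C@H]1[C@H](c1ccccc1)[C@H]2CO | intermediate
18 | 5-hydroxy-3-oxo-7-phenyl-1-(2-phenylethyl)-2-oxabicyclo[4.2.0]octane-8-carbaldehyde | OC1CC(=O)O[C@]2(CCc3ccccc3)[C@H]1[C@H](c1ccccc1)[C@H]2C=O | intermediate
19 | 2,2,6-trimethyl-4H-1,3-dioxin-4-one | CC1=CC(=O)OC(C)(C)O1 | starting material
20 | lithium dienolate of 19 | C=C1C=C([O-])OC(C)(C)O1.[Li+] | intermediate (not isolated)
21 | trimethyl[(2,2-dimethyl-6-methylidene-6H-1,3-dioxin-4-yl)oxy]silane | C=C1C=C(O[Si](C)(C)C)OC(C)(C)O1 | intermediate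
22 | 8-[2-(2,2-dimethyl-4-oxo-4H-1,3-dioxin-6-yl)-1-hydroxyethyl]-5-hydroxy-7-phenyl-1-(2-phenylethyl)-2-oxabicyclo[4.2.0]octan-3-one | OC1CC(=O)O[C@]2(CCc3ccccc3)[C@H]1[C@H](c1ccccc1)[C@H]2C(O)CC1=CC(=O)OC(C)(C)O1 | intermediate
23 | 8-[(2,2-dimethyl-4-oxo-4H-1,3-dioxin-6-yl)acetyl]-5-hydroxy-7-phenyl-1-(2-phenylethyl)-2-oxabicyclo[4.2.0]oct-4-en-3-one | OC1=CC(=O)O[C@]2(CCc3ccccc3)[C@H]1[C@H](c1ccccc1)[C@H]2C(=O)CC1=CC(=O)OC(C)(C)O1 | intermediate
24 | acylketene from 23 (Cd–CO–CH2–CO–CH=C=O) | OC1=CC(=O)O[C@]2(CCc3ccccc3)[C@H]1[C@H](c1ccccc1)[C@H]2C(=O)CC(=O)C=C=O | intermediate (not isolated)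
25 | (1R,6S,7S,8S)-5-hydroxy-8-(4-hydroxy-2-oxo-2H-pyran-6-yl)-7-phenyl-1-(2-phenylethyl)-2-oxabicyclo[4.2.0]oct-4-en-3-one | OC1=CC(=O)O[C@]2(CCc3ccccc3)[C@H]1[C@H](c1ccccc1)[C@H]2c1cc(O)cc(=O)o1 | intermediate
26 | (1R,6S,7S,8S)-5-methoxy-8-(4-methoxy-2-oxo-2H-pyran-6-yl)-7-phenyl-1-(2-phenylethyl)-2-oxabicyclo[4.2.0]oct-4-en-3-one | COC1=CC(=O)O[C@]2(CCc3ccccc3)[C@H]1[C@H](c1ccccc1)[C@H]2c1cc(OC)cc(=O)o1 | target

## Step count and least certain steps

Total step count: 17. Longest linear sequence: 15 steps (from 3 through steps 2 to 12 and 14 to 17).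

**Step 3 (key step).** Hydride transfer from the allylic ether CH2 of 2 to the keteniminium ion, and cationic oligomerisation of the electron-rich styrene, may outrun cycloaddition. Facial discrimination by the auxiliary may be weak, since only one methyl group flanks the approach. The β-aryloxy group may be lost by retro-oxa-Michael opening during hydrolysis. The fallback sets out from acid 3 (through acid chloride 5) and chromene 2 and returns at 9. Acid chloride 5 is dehydrohalogenated with Et3N to (benzyloxymethyl)ketene F1, which is combined with 2 under EtAlCl2 promotion in CH2Cl2 at −78 °C, a Lewis-acid-promoted ketene–alkene [2+2] cycloaddition that needs no iminium activation. This gives the racemic cyclobutanone F2, which is resolved by preparative chromatography on a chiral stationary phase to give 9. Half of the material and the auxiliary control are given up.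

**Step 5.** Oxidative addition into an electron-neutral, ortho-alkylated aryl ether may be too slow and the reaction may stall. Hydrogenolysis of the benzyl C–O bond may compete. The tertiary cyclobutanolate may undergo β-carbon elimination at nickel and open the ring. The fallback sets out from 10 and returns at 15. Heating 10 with PhSNa in N-methylpyrrolidone cleaves the CH2–O bond by SN2 attack and gives the phenol sulfide F3. PhNTf2 and K2CO3 give the aryl triflate F4, and Pd(OAc)2, 1,3-bis(diphenylphosphino)propane, HCO2H and Et3N in DMF reduce it to the phenyl compound F5. Bromoacetylation as in step 7 gives F6, NaIO4 gives the sulfoxide F7, and a Pummerer rearrangement (trifluoroacetic anhydride, 2,6-lutidine, then aq. NaHCO3) unmasks the aldehyde 15.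

**Step 4.** Enolisation toward Cb followed by loss of the aryloxide may compete with addition. Facial selectivity may suffer because the benzyloxymethyl group lies on the convex face next to the carbonyl. The fallback sets out from 9 and returns at 10. Lithium phenylacetylide with CeCl3 in THF at −78 °C, a smaller and less basic nucleophile, gives the propargylic alcohol F8. Hydrogenation of the triple bond over Pt/C in EtOAc, which leaves the benzyl ether, gives 10.

**Step 10.** Electron transfer to the aldehyde (ketyl formation and coupling) or protonation of the samarium enolate before ring closure may take over. Aldehyde 15 may epimerise at Cb on handling. The fallback sets out from 12 and returns at 16. Acetylation (Ac2O, DMAP, Et3N) gives the acetate F9, desilylation as in step 8 gives the alcohol F10, and Dess–Martin oxidation gives the aldehyde F11. LiN(SiMe3)2 in THF at −78 °C then forms the acetate enolate, which closes onto the aldehyde in an intramolecular aldol addition to give 16.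

**Step 17.** Methylation may occur at the carbonyl oxygen of the pyranone (giving the 2-methoxy-4-pyranone pattern) or at carbon between the carbonyl groups. Prolonged contact with carbonate may start loss of the Ca–O bond. The fallback sets out from 25 and returns at 26 and passes through no new compound (F0). It is a Mitsunobu O-methylation (PPh3, diisopropyl azodicarboxylate, MeOH, THF, 0 °C), which activates methanol and not the enolate and so avoids a basic medium.

## Further compounds

F1 | step 3 | (benzyloxymethyl)ketene, 4-(benzyloxy)but-1-en-1-one | O=C=CCOCc1ccccc1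
F2 | step 3 | racemate of 9 (both enantiomers shown) | O=C1[C@@H]2COc3ccccc3[C@@H]2[C@H]1COCc1ccccc1.O=C1[C@H]2COc3ccccc3[C@H]2[C@@H]1COCc1ccccc1
F3 | step 5 | 4-[(benzyloxy)methyl]-3-(2-hydroxyphenyl)-1-(2-phenylethyl)-2-[(phenylsulfanyl)methyl]cyclobutan-1-ol | O[C@]2(CCc3ccccc3)[C@H](CSc4ccccc4)[C@H](c1ccccc1O)[C@H]2COCc1ccccc1
F4 | step 5 | aryl triflate of F3 | O[C@]2(CCc3ccccc3)[C@H](CSc4ccccc4)[C@H](c1ccccc1OS(=O)(=O)C(F)(F)F)[C@H]2COCc1ccccc1
F5 | step 5 | 4-[(benzyloxy)methyl]-3-phenyl-1-(2-phenylethyl)-2-[(phenylsulfanyl)methyl]cyclobutan-1-ol | O[C@]2(CCc3ccccc3)[C@H](CSc4ccccc4)[C@H](c1ccccc1)[C@H]2COCc1ccccc1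
F6 | step 5 | bromoacetate of F5 | BrCC(=O)O[C@]2(CCc3ccccc3)[C@H](CSc4ccccc4)[C@H](c1ccccc1)[C@H]2COCc1ccccc1
F7 | step 5 | sulfoxide of F6 (epimers at sulfur) | BrCC(=O)O[C@]2(CCc3ccccc3)[C@H](CS(=O)c4ccccc4)[C@H](c1ccccc1)[C@H]2COCc1ccccc1
F8 | step 4 | 1-[(benzyloxy)methyl]-2-(phenylethynyl)-1,2a,3,8b-tetrahydro-2H-cyclobuta[c]chromen-2-ol (configuration as in 10) | O[C@]2(C#Cc3ccccc3)[C@@H]4COc5ccccc5[C@@H]4[C@H]2COCc1ccccc1
F9 | step 10 | acetate of 12 at the tertiary oxygen | CC(=O)O[C@]2(CCc3ccccc3)[C@H](CO[Si](CC)(CC)CC)[C@H](c1ccccc1)[C@H]2COCc1ccccc1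
F10 | step 10 | 4-[(benzyloxy)methyl]-2-(hydroxymethyl)-3-phenyl-1-(2-phenylethyl)cyclobutyl acetate | CC(=O)O[C@]2(CCc3ccccc3)[C@H](CO)[C@H](c1ccccc1)[C@H]2COCc1ccccc1
F11 | step 10 | 4-[(benzyloxy)methyl]-2-formyl-3-phenyl-1-(2-phenylethyl)cyclobutyl acetate | CC(=O)O[C@]2(CCc3ccccc3)[C@H](C=O)[C@H](c1ccccc1)[C@H]2COCc1ccccc1
F0 | step 17 | none | none
A1 | alternative 1 | cyclobutanol with a 2,2-dimethyl-4-oxo-1,3-dioxin-6-yl group on Cb and a (2,2-dimethyl-4-oxo-1,3-dioxin-6-yl)acetyl group on Cd | O[C@]2(CCc3ccccc3)[C@H](C1=CC(=O)OC(C)(C)O1)[C@H](c1ccccc1)[C@H]2C(=O)CC1=CC(=O)OC(C)(C)O1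
A2 | alternative 1 | bis(4-hydroxy) analogue of the target (identical with 25) | OC1=CC(=O)O[C@]2(CCc3ccccc3)[C@H]1[C@H](c1ccccc1)[C@H]2c1cc(O)cc(=O)o1
A3 | alternative 2 | tert-butyl 2-oxo-4-phenyl-6-(2-phenylethyl)-2H-pyran-5-carboxylate | O=C1C=C(c2ccccc2)C(C(=O)OC(C)(C)C)=C(CCc2ccccc2)O1
A4 | alternative 2 | tert-butyl 3-oxo-5-phenyl-1-(2-phenylethyl)-2-oxabicyclo[2.2.0]hex-5-ene-6-carboxylate | O=C1O[C@]2(CCc3ccccc3)[C@H]1C(c1ccccc1)=C2C(=O)OC(C)(C)C
A5 | alternative 3 | methyl [1,3-dihydroxy-2-(methanesulfonyloxy)-5-phenyl-3-(2-phenylethyl)-4-{[(tert-butyldimethylsilyl)oxy]methyl}cyclopentyl]acetate (three oxygens cis) | COC(=O)C[C@]1(O)[C@@H](OS(C)(=O)=O)[C@](O)(CCc2ccccc2)[C@H](CO[Si](C)(C)C(C)(C)C)[C@H]1c1ccccc1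
A6 | alternative 3 | 8-{[(tert-butyldimethylsilyl)oxy]methyl}-7-phenyl-1-(2-phenylethyl)-2-oxabicyclo[4.2.0]octane-3,5-dione | O=C1CC(=O)O[C@]2(CCc3ccccc3)[C@H]1[C@H](c1ccccc1)[C@H]2CO[Si](C)(C)C(C)(C)C
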